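**Retrosynthetic overview**
- C4 of ring C is an isolated carbonyl carbon. One neighbour is C4a of ring A, which has the OMe-bearing C5 and the O1-bearing C8a on either side; the other is C3, to which ring B and the enol-ether carbon C2 are attached.
- Both C4a–C4 and C4–C3 are cut at once: a ring-A aryl iodide, carbon monoxide (as C4) and a 1-aryl-2-methoxyvinyl boronate are joined by a palladium-catalysed carbonylative Suzuki–Miyaura coupling.
- The ring-A iodide comes from 5-methoxyresorcinol by TIPS/MOM differentiation and directed lithiation–iodination between OMe and OMOM.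
- The ring-B boronate comes from 5-bromovanillin. Its methyl group is moved from O3 to O4 (demethylation, selective 4-O-methylation), followed by MOM protection, Stille prenylation, methoxymethylene Wittig, bromination–dehydrobromination and Miyaura borylation.
- Rings A and B are bought as arenes; ring C closes last (O1–C2) when acid removes the MOM groups and methanol is lost; fluoride then frees the 7-OH.

Key step: step 11

Remark on the chemistry: the 2-methoxyvinyl intermediates are drawn with OMe cis to Br, B or C=O, the geometry expected from the dehydrobromination and kept by both palladium steps; it has no bearing on the outcome, because C2 enters the pyranone ring by addition–elimination, so a minor geometric isomer would converge on the same product.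

**Route**

Step 1
Reactants: 1 5-methoxyresorcinol
Product: 2 3-methoxy-5-(triisopropylsilyloxy)phenol
Conditions: TIPSCl (0.9 equiv), imidazole, DMF, 0 °C to rt; diol and bis-silyl ether recycled
Reagents that add atoms: triisopropylsilyl chloride, CC(C)[Si](Cl)(C(C)C)C(C)C
Why: O-silylation of a phenol; the two hydroxyls of 1 are equivalent, so a slight deficit of silyl chloride should give mainly the mono-ether, which differs enough in polarity from diol and bis-ether to be separated.

Step 2
Reactants: 2 3-methoxy-5-(triisopropylsilyloxy)phenol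
Product: 3 1-methoxy-3-(methoxymethoxy)-5-(triisopropylsilyloxy)benzene
Conditions: MOMCl, iPr2NEt, CH2Cl2, 0 °C to rt
Reagents that add atoms: chloromethyl methyl ether, COCCl
Why: Williamson-type O-alkylation of the remaining phenol under amine base, conditions that leave the aryl silyl ether untouched.

Step 3
Reactants: 3 1-methoxy-3-(methoxymethoxy)-5-(triisopropylsilyloxy)benzene
Product: 5 2-iodo-1-methoxy-3-(methoxymethoxy)-5-(triisopropylsilyloxy)benzene, via aryllithium 4 (not isolated)
Conditions: n-BuLi, THF, 0 °C; then I2, THF, −78 °C to rt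
Reagents that add atoms: iodine, II
Why: Directed ortho-metalation: the C2 proton lies between the methoxy and methoxymethoxy groups, which cooperate in binding n-BuLi, whereas the bulky, poorly coordinating silyloxy group screens both of its ortho positions, so the iodine quench should place iodine at C2 only.

Step 4
Reactants: 6 5-bromovanillin
Product: 7 3-bromo-4,5-dihydroxybenzaldehyde
Conditions: AlCl3, pyridine, CH2Cl2, reflux; aq. HCl work-up
Reagents that add atoms: none
Why: AlCl3–pyridine ether cleavage through the aluminium chelate of the ortho-hydroxy anisole, the methyl group passing to pyridine; it is needed because ring B requires OH at C3' and OMe at C4', the reverse of the pattern in 6.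

Step 5
Reactants: 7 3-bromo-4,5-dihydroxybenzaldehyde
Product: 8 3-bromo-5-hydroxy-4-methoxybenzaldehyde
Conditions: MeI (1.1 equiv), Li2CO3, DMF, 40 °C
Reagents that add atoms: iodomethane, CI
Why: Regioselective Williamson O-methylation: the 4-OH, para to the formyl group and ortho to bromine, is much the more acidic, so the weak base Li2CO3 should form only that phenoxide, which methyl iodide alkylates while the 5-OH stays free.

Step 6
Reactants: 8 3-bromo-5-hydroxy-4-methoxybenzaldehyde
Product: 9 3-bromo-4-methoxy-5-(methoxymethoxy)benzaldehyde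
Conditions: MOMCl, iPr2NEt, CH2Cl2, 0 °C to rt
Reagents that add atoms: chloromethyl methyl ether, COCCl
Why: Williamson-type MOM protection of the single remaining phenol, compatible with aldehyde and aryl bromide.

Step 7
Reactants: 9 3-bromo-4-methoxy-5-(methoxymethoxy)benzaldehyde
Product: 10 4-methoxy-3-(methoxymethoxy)-5-(3-methylbut-2-enyl)benzaldehyde
Conditions: tributyl(3-methylbut-2-enyl)stannane, Pd(PPh3)4 (5 mol%), DMF, 100 °C
Reagents that add atoms: tributyl(3-methylbut-2-enyl)stannane, CCCC[Sn](CCCC)(CCCC)CC=C(C)C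
Why: Stille cross-coupling: oxidative addition to the aryl bromide, allyl transfer from tin and reductive elimination at the less substituted allyl terminus should give the linear prenyl arene under neutral conditions that spare the aldehyde and the MOM ether.

Step 8
Reactants: 10 4-methoxy-3-(methoxymethoxy)-5-(3-methylbut-2-enyl)benzaldehyde; 11 (methoxymethyl)triphenylphosphonium chloride
Product: 13 2-methoxy-1-(methoxymethoxy)-5-(2-methoxyvinyl)-3-(3-methylbut-2-enyl)benzene (E/Z mixture), via phosphorus ylide 12 (not isolated)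
Conditions: NaN(SiMe3)2, THF, 0 °C; then 10, 0 °C to rt
Reagents that add atoms: none
Why: Wittig olefination with a non-stabilised alkoxymethylene ylide should give the methyl enol ether as an E/Z mixture, and both isomers serve in the next step because bromine addition removes the alkene geometry.

Step 9
Reactants: 13 2-methoxy-1-(methoxymethoxy)-5-(2-methoxyvinyl)-3-(3-methylbut-2-enyl)benzene (E/Z mixture)
Product: 15 (Z)-5-(1-bromo-2-methoxyvinyl)-2-methoxy-1-(methoxymethoxy)-3-(3-methylbut-2-enyl)benzene, via vicinal dibromide 14 (not isolated)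
Conditions: Br2 (1.0 equiv), CH2Cl2, −78 °C; then DBU, −78 °C to rt
Reagents that add atoms: bromine, BrBr
Why: Electrophilic bromine addition followed by dehydrobromination: the enol ether is orders of magnitude more nucleophilic than the trisubstituted prenyl alkene, so one equivalent of Br2 at −78 °C should add only there, after which the anomeric bromide ionises and DBU removes the benzylic proton, leaving bromine on the aryl-bearing carbon and cis to OMe.

Step 10
Reactants: 15 (Z)-5-(1-bromo-2-methoxyvinyl)-2-methoxy-1-(methoxymethoxy)-3-(3-methylbut-2-enyl)benzene; 16 bis(pinacolato)diboron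
Product: 17 (E)-2-{2-methoxy-1-[4-methoxy-3-(methoxymethoxy)-5-(3-methylbut-2-enyl)phenyl]vinyl}-4,4,5,5-tetramethyl-1,3,2-dioxaborolane (boron cis to OMe)
Conditions: PdCl2(PPh3)2 (3 mol%), PPh3 (6 mol%), KOPh, toluene, 50 °C
Reagents that add atoms: none
Why: Miyaura borylation of an alkenyl bromide with retention of alkene geometry; the mild base KOPh promotes boron transfer without setting off Suzuki coupling between product and unreacted bromide.

Step 11
Reactants: 5 2-iodo-1-methoxy-3-(methoxymethoxy)-5-(triisopropylsilyloxy)benzene; 17 (E)-2-{2-methoxy-1-[4-methoxy-3-(methoxymethoxy)-5-(3-methylbut-2-enyl)phenyl]vinyl}-4,4,5,5-tetramethyl-1,3,2-dioxaborolane; 18 carbon monoxide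
Product: 19 (Z)-3-methoxy-1-[2-methoxy-6-(methoxymethoxy)-4-(triisopropylsilyloxy)phenyl]-2-[4-methoxy-3-(methoxymethoxy)-5-(3-methylbut-2-enyl)phenyl]prop-2-en-1-one
Conditions: Pd(PPh3)4 (5 mol%), K2CO3 (3 equiv), CO (1 atm), anisole, 80 °C; 17 added slowly
Reagents that add atoms: none
Why: Zerovalent palladium inserts into the C–I bond of 5, CO inserts into the aryl–palladium bond to give an aroyl complex of divalent palladium, carbonate-assisted transmetalation transfers the alkenyl group of 17 with retention, and reductive elimination forms C4–C3 after C4a–C4. The closest known reaction type is the carbonylative Suzuki–Miyaura coupling of aryl iodides with alkenyl boronates to aryl vinyl ketones. No ring closes and no stereocentre is formed; the alkene geometry of 17 is carried over and is lost later at ring closure. The selectivity needed is carbonylative over direct aryl–alkenyl coupling: the aryl–palladium bond of 5 is flanked by OMe and OCH2OMe, so transmetalation at that stage is slow while CO insertion relieves the crowding, and the CO atmosphere together with slow addition of the boronate reinforces this. The prenyl alkene, both MOM ethers and the TIPS ether should be inert to the carbonate base and the neutral palladium intermediates.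

Step 12
Reactants: 19 (Z)-3-methoxy-1-[2-methoxy-6-(methoxymethoxy)-4-(triisopropylsilyloxy)phenyl]-2-[4-methoxy-3-(methoxymethoxy)-5-(3-methylbut-2-enyl)phenyl]prop-2-en-1-one
Product: 21 3-[3-hydroxy-4-methoxy-5-(3-methylbut-2-enyl)phenyl]-5-methoxy-7-(triisopropylsilyloxy)-4H-chromen-4-one, via bisphenol enone 20 (not isolated)
Conditions: HCl (1 M), MeOH, 45 °C
Reagents that add atoms: none
Why: Acid-catalysed acetal methanolysis frees both phenols, after which the C8a hydroxyl adds to the enol-ether carbon C2 (6-endo-trig oxa-Michael addition) and methanol is eliminated to give the chromen-4-one; the 5-OMe side cannot cyclise and the prenyl group has no ortho hydroxyl to trap it.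

Step 13
Reactants: 21 3-[3-hydroxy-4-methoxy-5-(3-methylbut-2-enyl)phenyl]-5-methoxy-7-(triisopropylsilyloxy)-4H-chromen-4-one
Product: 22 7-hydroxy-3-[3-hydroxy-4-methoxy-5-(3-methylbut-2-enyl)phenyl]-5-methoxy-4H-chromen-4-one (EANPDB:LEGU_00347)
Conditions: Bu4NF, AcOH, THF, 0 °C
Reagents that add atoms: none
Why: Fluoride-mediated desilylation of the aryl silyl ether, buffered with acetic acid so that the base-sensitive pyranone ring is not opened.

**Compound list**
1 | 5-methoxyresorcinol | COc1cc(O)cc(O)c1 | starting material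
2 | 3-methoxy-5-(triisopropylsilyloxy)phenol | COc1cc(O)cc(O[Si](C(C)C)(C(C)C)C(C)C)c1 | intermediate
3 | 1-methoxy-3-(methoxymethoxy)-5-(triisopropylsilyloxy)benzene | COCOc1cc(OC)cc(O[Si](C(C)C)(C(C)C)C(C)C)c1 | intermediate
4 | [2-methoxy-6-(methoxymethoxy)-4-(triisopropylsilyloxy)phenyl]lithium (formed in the flask) | [Li]c1c(OC)cc(O[Si](C(C)C)(C(C)C)C(C)C)cc1OCOC | intermediate
5 | 2-iodo-1-methoxy-3-(methoxymethoxy)-5-(triisopropylsilyloxy)benzene | COCOc1cc(O[Si](C(C)C)(C(C)C)C(C)C)cc(OC)c1I | intermediate
6 | 5-bromovanillin | COc1cc(C=O)cc(Br)c1O | starting material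
7 | 3-bromo-4,5-dihydroxybenzaldehyde | O=Cc1cc(O)c(O)c(Br)c1 | intermediate
8 | 3-bromo-5-hydroxy-4-methoxybenzaldehyde | COc1c(O)cc(C=O)cc1Br | intermediate
9 | 3-bromo-4-methoxy-5-(methoxymethoxy)benzaldehyde | COCOc1cc(C=O)cc(Br)c1OC | intermediate
10 | 4-methoxy-3-(methoxymethoxy)-5-(3-methylbut-2-enyl)benzaldehyde | COCOc1cc(C=O)cc(CC=C(C)C)c1OC | intermediate
11 | (methoxymethyl)triphenylphosphonium chloride | COC[P+](c1ccccc1)(c1ccccc1)c1ccccc1.[Cl-] | starting material
12 | (methoxymethylene)triphenylphosphorane (formed in the flask) | COC=P(c1ccccc1)(c1ccccc1)c1ccccc1 | intermediate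
13 | 2-methoxy-1-(methoxymethoxy)-5-(2-methoxyvinyl)-3-(3-methylbut-2-enyl)benzene, E/Z mixture (no alkene descriptor because both isomers are used) | COC=Cc1cc(OCOC)c(OC)c(CC=C(C)C)c1 | intermediate
14 | 5-(1,2-dibromo-2-methoxyethyl)-2-methoxy-1-(methoxymethoxy)-3-(3-methylbut-2-enyl)benzene, diastereomer mixture (formed in the flask) | COC(Br)C(Br)c1cc(OCOC)c(OC)c(CC=C(C)C)c1 | intermediate
15 | (Z)-5-(1-bromo-2-methoxyvinyl)-2-methoxy-1-(methoxymethoxy)-3-(3-methylbut-2-enyl)benzene (Br cis to OMe) | CO/C=C(\Br)c1cc(OCOC)c(OC)c(CC=C(C)C)c1 | intermediate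
16 | bis(pinacolato)diboron | CC1(C)OB(OC1(C)C)B1OC(C)(C)C(C)(C)O1 | starting material
17 | (E)-2-{2-methoxy-1-[4-methoxy-3-(methoxymethoxy)-5-(3-methylbut-2-enyl)phenyl]vinyl}-4,4,5,5-tetramethyl-1,3,2-dioxaborolane (B cis to OMe) | CO/C=C(\B1OC(C)(C)C(C)(C)O1)c1cc(OCOC)c(OC)c(CC=C(C)C)c1 | intermediate
18 | carbon monoxide | [C-]#[O+] | starting material
19 | (Z)-3-methoxy-1-[2-methoxy-6-(methoxymethoxy)-4-(triisopropylsilyloxy)phenyl]-2-[4-methoxy-3-(methoxymethoxy)-5-(3-methylbut-2-enyl)phenyl]prop-2-en-1-one | CO/C=C(\C(=O)c1c(OC)cc(O[Si](C(C)C)(C(C)C)C(C)C)cc1OCOC)c1cc(OCOC)c(OC)c(CC=C(C)C)c1 | intermediate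
20 | (Z)-1-[2-hydroxy-6-methoxy-4-(triisopropylsilyloxy)phenyl]-2-[3-hydroxy-4-methoxy-5-(3-methylbut-2-enyl)phenyl]-3-methoxyprop-2-en-1-one (formed in the flask) | CO/C=C(\C(=O)c1c(OC)cc(O[Si](C(C)C)(C(C)C)C(C)C)cc1O)c1cc(O)c(OC)c(CC=C(C)C)c1 | intermediate
21 | 3-[3-hydroxy-4-methoxy-5-(3-methylbut-2-enyl)phenyl]-5-methoxy-7-(triisopropylsilyloxy)-4H-chromen-4-one | COc1c(O)cc(-c2coc3cc(O[Si](C(C)C)(C(C)C)C(C)C)cc(OC)c3c2=O)cc1CC=C(C)C | intermediate
22 | 7-hydroxy-3-[3-hydroxy-4-methoxy-5-(3-methylbut-2-enyl)phenyl]-5-methoxy-4H-chromen-4-one | COc1c(O)cc(-c2coc3cc(O)cc(OC)c3c2=O)cc1CC=C(C)C | target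

**Step count**
Total: 13 steps. Longest linear sequence: 10 steps (steps 4 to 13, from 5-bromovanillin).

**Steps most likely to fail**

1. Step 11. Direct aryl–alkenyl coupling without CO uptake, or protodeboronation of the alkenyl boronate before acyl transfer, may compete, and oxidative addition to the electron-rich, hindered iodide may be slow. The fallback sets out from arene 3 and bromide 15 and comes back at enone 19. Lithiation of 3 as in step 3 and quenching of aryllithium 4 with DMF would give 2-methoxy-6-(methoxymethoxy)-4-(triisopropylsilyloxy)benzaldehyde F1. Bromine–lithium exchange on 15 with t-BuLi (2 equiv, THF, −78 °C) would give (E)-{2-methoxy-1-[4-methoxy-3-(methoxymethoxy)-5-(3-methylbut-2-enyl)phenyl]vinyl}lithium F2, which should be stable because lithium is cis to OMe. Addition of F2 to F1 would give racemic (Z)-3-methoxy-1-[2-methoxy-6-(methoxymethoxy)-4-(triisopropylsilyloxy)phenyl]-2-[4-methoxy-3-(methoxymethoxy)-5-(3-methylbut-2-enyl)phenyl]prop-2-en-1-ol F3. Oxidation of F3, an allylic and benzylic alcohol, with MnO2 in CH2Cl2 would give 19.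

2. Step 9. Bromine may also add to the prenyl double bond, or hydrogen bromide may be lost in the wrong direction through the electron-rich benzylic position. The fallback avoids bromine; it sets out from aldehyde 10 and comes back at boronate 17. Tin–lithium exchange between tributyl(methoxymethyl)stannane and n-BuLi (THF, −78 °C) would give methoxymethyllithium F4. Addition of F4 to 10 would give racemic 2-methoxy-1-[4-methoxy-3-(methoxymethoxy)-5-(3-methylbut-2-enyl)phenyl]ethanol F5. Dess–Martin periodinane would oxidise F5 to 2-methoxy-1-[4-methoxy-3-(methoxymethoxy)-5-(3-methylbut-2-enyl)phenyl]ethanone F6. KN(SiMe3)2 in THF at −78 °C would convert F6 into the chelated potassium (Z)-2-methoxy-1-[4-methoxy-3-(methoxymethoxy)-5-(3-methylbut-2-enyl)phenyl]ethenolate F7. Trapping of F7 with PhNTf2 would give (Z)-2-methoxy-1-[4-methoxy-3-(methoxymethoxy)-5-(3-methylbut-2-enyl)phenyl]vinyl trifluoromethanesulfonate F8. Miyaura borylation of F8 with 16 under the conditions of step 10 would give 17 with the same geometry.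

3. Step 7. Allyl transposition during transfer from tin may form the bond at the tertiary terminus and give the reverse-prenyl isomer. The fallback builds the prenyl group by olefin metathesis; it sets out from bromide 9 and comes back at aldehyde 10. Stille coupling of 9 with allyltributylstannane (Pd(PPh3)4, DMF, 100 °C), which has no regiochemical ambiguity, would give 3-allyl-4-methoxy-5-(methoxymethoxy)benzaldehyde F9. Cross-metathesis of F9 with 2-methyl-2-butene (second-generation Grubbs catalyst, CH2Cl2, 40 °C) would give 10.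

**Further compounds**
F1 | step 11 | 2-methoxy-6-(methoxymethoxy)-4-(triisopropylsilyloxy)benzaldehyde | COCOc1cc(O[Si](C(C)C)(C(C)C)C(C)C)cc(OC)c1C=O
F2 | step 11 | (E)-{2-methoxy-1-[4-methoxy-3-(methoxymethoxy)-5-(3-methylbut-2-enyl)phenyl]vinyl}lithium | CO/C=C(\[Li])c1cc(OCOC)c(OC)c(CC=C(C)C)c1
F3 | step 11 | racemic (Z)-3-methoxy-1-[2-methoxy-6-(methoxymethoxy)-4-(triisopropylsilyloxy)phenyl]-2-[4-methoxy-3-(methoxymethoxy)-5-(3-methylbut-2-enyl)phenyl]prop-2-en-1-ol | CO/C=C(\C(O)c1c(OC)cc(O[Si](C(C)C)(C(C)C)C(C)C)cc1OCOC)c1cc(OCOC)c(OC)c(CC=C(C)C)c1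
F4 | step 9 | methoxymethyllithium | [Li]COC
F5 | step 9 | racemic 2-methoxy-1-[4-methoxy-3-(methoxymethoxy)-5-(3-methylbut-2-enyl)phenyl]ethanol | COCC(O)c1cc(OCOC)c(OC)c(CC=C(C)C)c1
F6 | step 9 | 2-methoxy-1-[4-methoxy-3-(methoxymethoxy)-5-(3-methylbut-2-enyl)phenyl]ethanone | COCC(=O)c1cc(OCOC)c(OC)c(CC=C(C)C)c1
F7 | step 9 | potassium (Z)-2-methoxy-1-[4-methoxy-3-(methoxymethoxy)-5-(3-methylbut-2-enyl)phenyl]ethenolate | CO/C=C(\[O-])c1cc(OCOC)c(OC)c(CC=C(C)C)c1.[K+]
F8 | step 9 | (Z)-2-methoxy-1-[4-methoxy-3-(methoxymethoxy)-5-(3-methylbut-2-enyl)phenyl]vinyl trifluoromethanesulfonate | CO/C=C(\OS(=O)(=O)C(F)(F)F)c1cc(OCOC)c(OC)c(CC=C(C)C)c1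
F9 | step 7 | 3-allyl-4-methoxy-5-(methoxymethoxy)benzaldehyde | COCOc1cc(C=O)cc(CC=C)c1OC
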